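**Retrosynthetic overview**
1. Isocycloheterophyllin ⇐ its 4',5'-bis-silyl ether; the C6 prenyl ⇐ a 5-O-allyl group (aromatic Claisen rearrangement, then cross-metathesis).
2. Key disconnection: the aryl–O–C(=CMe2) enol ether bond of the oxepine ⇐ free 2'-phenol + 2-bromo-3-methylbut-2-enyl chain on C3 (intramolecular copper-catalysed O-vinylation; last ring formed).
3. Pyranone ring ⇐ cyclodehydration of a C-alkylated 1,3-diketone ⇐ C-aroylation of a ring A methyl ketone by a ring B benzoyl chloride, then C-alkylation with 1,2-dibromo-3-methylbut-2-ene.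
4. Ring A ketone ⇐ phloroacetophenone: dimethylpyran by propargyl ether Claisen/oxa-6π; the second ortho-OH is blocked as the allyl ether so that only the correct OH can close the pyranone.
5. Order of ring formation: dimethylpyran, then pyranone, then oxepine.

Assumption: the target has no stereocentre (both side-chain alkenes end in CMe2 and the pyran alkene is ring-locked), so the "single enantiomer" is the achiral compound itself; flavone numbering (C2–C8, primed ring B positions) is used for the advanced intermediates.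

**Step 1**
Reactants: 1 2,4,6-trihydroxyacetophenone
Product: 2 1-[2,6-dihydroxy-4-(2-methylbut-3-yn-2-yloxy)phenyl]ethanone
Conditions: 3-chloro-3-methylbut-1-yne (1.1 equiv), K2CO3 (1.2 equiv), KI (0.2 equiv), CuI (2 mol%), acetone, 56 °C
Reagents that add atoms: 3-chloro-3-methylbut-1-yne, C#CC(C)(C)Cl
Why: Williamson-type etherification with a tertiary propargylic chloride (copper acetylide assisted) occurs at the 4-hydroxyl because it is the only phenol not hydrogen-bonded to the ketone and is the most acidic one.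

**Step 2**
Reactants: 2 1-[2,6-dihydroxy-4-(2-methylbut-3-yn-2-yloxy)phenyl]ethanone
Product: 3 1-[2-(allyloxy)-6-hydroxy-4-(2-methylbut-3-yn-2-yloxy)phenyl]ethanone
Conditions: allyl bromide (1.1 equiv), K2CO3 (1.5 equiv), acetone, 56 °C
Reagents that add atoms: allyl bromide, C=CCBr
Why: Williamson ether synthesis on two equivalent chelated hydroxyls stops at the mono-ether because the remaining hydroxyl is then held in a stronger hydrogen bond to the ketone, and this allyl ether later blocks the wrong pyranone closure and delivers the C6 carbon chain.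

**Step 3**
Reactants: 3 1-[2-(allyloxy)-6-hydroxy-4-(2-methylbut-3-yn-2-yloxy)phenyl]ethanone
Product: 4 1-[7-(allyloxy)-5-hydroxy-2,2-dimethyl-2H-chromen-6-yl]ethanone
Conditions: DMF, 130 °C, argon
Reagents that add atoms: none
Why: Aryl propargyl ether Claisen rearrangement, 1,5-hydrogen shift and oxa-6π electrocyclisation build the dimethylpyran, the [3,3] shift going to the ring carbon next to the chelated hydroxyl because that path keeps the resonance-assisted OH···O=C hydrogen bond (bond fixation as in resacetophenone ethers), while 130 °C is too low for the allyl ether to rearrange.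

**Step 4**
Reactants: 5 2,4,5-trihydroxybenzaldehyde
Product: 6 2-hydroxy-4,5-bis(triisopropylsilyloxy)benzaldehyde
Conditions: chlorotriisopropylsilane (2.1 equiv), imidazole (4 equiv), DMF, 0 to 25 °C
Reagents that add atoms: chlorotriisopropylsilane, CC(C)[Si](Cl)(C(C)C)C(C)C
Why: Silyl ether formation takes the free 4- and 5-hydroxyls, whereas the 2-hydroxyl is hydrogen-bonded to the aldehyde and too hindered for the bulky silyl chloride.

**Step 5**
Reactants: 6 2-hydroxy-4,5-bis(triisopropylsilyloxy)benzaldehyde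
Product: 7 2-(methoxymethoxy)-4,5-bis(triisopropylsilyloxy)benzaldehyde
Conditions: chloromethyl methyl ether (1.5 equiv), N,N-diisopropylethylamine (2 equiv), CH2Cl2, 0 to 25 °C
Reagents that add atoms: chloromethyl methyl ether, COCCl
Why: O-alkylation of the remaining phenol gives the acetal (MOM) ether, which differs from the silyl ethers in being acid-labile and keeps the ring B ortho-oxygen from competing in the later pyranone closure.

**Step 6**
Reactants: 7 2-(methoxymethoxy)-4,5-bis(triisopropylsilyloxy)benzaldehyde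
Product: 8 2-(methoxymethoxy)-4,5-bis(triisopropylsilyloxy)benzoic acid
Conditions: NaClO2, NaH2PO4, 2-methylbut-2-ene, t-BuOH/H2O, 0 to 25 °C
Reagents that add atoms: sodium chlorite NaClO2, [Na+].[O-]Cl=O
Why: Pinnick oxidation converts the aldehyde into the acid under buffered conditions while the alkene scavenger removes hypochlorous acid, so the electron-rich ring and the acetal and silyl ethers are untouched.

**Step 7**
Reactants: 8 2-(methoxymethoxy)-4,5-bis(triisopropylsilyloxy)benzoic acid; 4 1-[7-(allyloxy)-5-hydroxy-2,2-dimethyl-2H-chromen-6-yl]ethanone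
Product: 10 1-[7-(allyloxy)-5-hydroxy-2,2-dimethyl-2H-chromen-6-yl]-3-[2-(methoxymethoxy)-4,5-bis(triisopropylsilyloxy)phenyl]propane-1,3-dione, via aroyl chloride 9 (not isolated)
Conditions: (a) 8, 1-chloro-N,N,2-trimethylprop-1-en-1-amine, CH2Cl2, 0 °C; (b) 4, LiN(SiMe3)2 (3.3 equiv), THF, −78 °C, then the solution from (a), −78 to 0 °C; aq NH4Cl
Reagents that add atoms: none
Why: Claisen-type C-aroylation of the lithium phenoxide–enolate dianion of the methyl ketone gives the 1,3-diketone directly, any O-aroyl ester being carried on by Baker–Venkataraman acyl transfer under the excess amide base, and the acid chloride is made under neutral conditions so the acetal and silyl ethers survive.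

**Step 8**
Reactants: 11 3-methylbuta-1,2-diene
Product: 13 1,2-dibromo-3-methylbut-2-ene, via 2,3-dibromo-3-methylbut-1-ene 12 (not isolated)
Conditions: Br2 (1.0 equiv), CH2Cl2, −78 °C; then LiBr (5 mol%), 25 °C
Reagents that add atoms: bromine, BrBr
Why: Electrophilic addition of bromine to the allene places one bromine on the central carbon, and the kinetic tertiary allylic bromide equilibrates by allylic 1,3-bromide shift to the primary bromide with the more substituted alkene.

**Step 9**
Reactants: 10 1-[7-(allyloxy)-5-hydroxy-2,2-dimethyl-2H-chromen-6-yl]-3-[2-(methoxymethoxy)-4,5-bis(triisopropylsilyloxy)phenyl]propane-1,3-dione; 13 1,2-dibromo-3-methylbut-2-ene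
Product: 14 1-[7-(allyloxy)-5-hydroxy-2,2-dimethyl-2H-chromen-6-yl]-2-(2-bromo-3-methylbut-2-enyl)-3-[2-(methoxymethoxy)-4,5-bis(triisopropylsilyloxy)phenyl]propane-1,3-dione (racemic)
Conditions: 13 (1.2 equiv), K2CO3 (1.5 equiv), acetone, 25 °C
Reagents that add atoms: none
Why: SN2 C-alkylation of the soft potassium enolate of the 1,3-diketone by the primary allylic bromide installs the whole C5 chain with its vinyl bromide, the chelated ring A phenol being far less nucleophilic, and the new stereocentre is racemic and is removed in step 10.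

**Step 10**
Reactants: 14 1-[7-(allyloxy)-5-hydroxy-2,2-dimethyl-2H-chromen-6-yl]-2-(2-bromo-3-methylbut-2-enyl)-3-[2-(methoxymethoxy)-4,5-bis(triisopropylsilyloxy)phenyl]propane-1,3-dione (racemic)
Product: 16 5-(allyloxy)-3-(2-bromo-3-methylbut-2-enyl)-2-[2-hydroxy-4,5-bis(triisopropylsilyloxy)phenyl]-8,8-dimethyl-4H,8H-pyrano[2,3-h]chromen-4-one, via MOM-protected flavone 15 (not isolated)
Conditions: p-TsOH·H2O (0.2 equiv), toluene, 60 °C; then MeOH, HCl (1 M), 45 °C
Reagents that add atoms: none
Why: Acid-catalysed cyclodehydration of the 2-hydroxyaryl 1,3-diketone (the closing stage of a Baker–Venkataraman flavone synthesis) can only use the single free phenol, the one next to the pyran carbon, which fixes the angular ring fusion, and acid methanolysis in the same flask then removes the MOM acetal but not the silyl or allyl ethers.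

**Step 11**
Reactants: 16 5-(allyloxy)-3-(2-bromo-3-methylbut-2-enyl)-2-[2-hydroxy-4,5-bis(triisopropylsilyloxy)phenyl]-8,8-dimethyl-4H,8H-pyrano[2,3-h]chromen-4-one
Product: 17 5-O-allyl-6-deprenyl-4',5'-bis-O-(triisopropylsilyl)isocycloheterophyllin
Conditions: CuI (10 mol%), 3,4,7,8-tetramethyl-1,10-phenanthroline (20 mol%), K3PO4 (2 equiv), toluene, 100 °C, argon
Reagents that add atoms: none
Why: Proposed new method: an Ullmann-type intramolecular O-vinylation in which the potassium 2'-phenoxide binds monovalent copper carrying the phenanthroline ligand, the C(sp2)–Br bond of the fully substituted 2-bromo-3-methylbut-2-enyl chain (held 1,7 to the oxygen by the rigid 2-arylchromone) adds oxidatively to give a trivalent alkenyl(aryloxo)copper species and C–O reductive elimination closes the seven-membered exocyclic aryl enol ether with the alkene fixed by the bromide position because no hydride elimination or acid is involved; the closest known reaction type is copper-catalysed O-vinylation of phenols by vinyl halides, including intramolecular four- to six-membered ring closures onto less substituted vinyl bromides, which to my knowledge has not been shown for a tetrasubstituted vinyl bromide or a seven-membered ring.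

**Step 12**
Reactants: 17 5-O-allyl-6-deprenyl-4',5'-bis-O-(triisopropylsilyl)isocycloheterophyllin
Product: 18 6-allyl-6-deprenyl-4',5'-bis-O-(triisopropylsilyl)isocycloheterophyllin
Conditions: 1,2-dichlorobenzene, 190 °C, sealed tube, argon
Reagents that add atoms: none
Why: Aromatic Claisen rearrangement moves the 5-O-allyl group to C6, the only open ortho position, and tautomerisation gives the chelated 5-hydroxyl, while the enol ether, the chromene and the silyl ethers tolerate neutral heating.

**Step 13**
Reactants: 18 6-allyl-6-deprenyl-4',5'-bis-O-(triisopropylsilyl)isocycloheterophyllin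
Product: 19 4',5'-bis-O-(triisopropylsilyl)isocycloheterophyllin
Conditions: second-generation Grubbs catalyst RuCl2(=CHPh)(H2IMes)(PCy3) (5 mol%), 2-methylbut-2-ene (20 equiv), CH2Cl2, 40 °C
Reagents that add atoms: 2-methylbut-2-ene, CC=C(C)C
Why: Olefin cross-metathesis of the terminal allyl group with excess 2-methylbut-2-ene gives the prenyl group with loss of propene, while the chromene alkene and the tetrasubstituted enol ether are too hindered to react.

**Step 14**
Reactants: 19 4',5'-bis-O-(triisopropylsilyl)isocycloheterophyllin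
Product: 20 isocycloheterophyllin
Conditions: Bu4NF (2.2 equiv), AcOH (2.5 equiv), THF, 0 °C, argon
Reagents that add atoms: none
Why: Fluoride cleavage of the two aryl silyl ethers under acetic acid buffering frees the catechol without the aqueous acid that would hydrolyse the enol ether or cyclise the prenyl group onto the 5-hydroxyl.

**Compound list**
1 | 2,4,6-trihydroxyacetophenone | CC(=O)c1c(O)cc(O)cc1O | starting material
2 | 1-[2,6-dihydroxy-4-(2-methylbut-3-yn-2-yloxy)phenyl]ethanone | CC(=O)c1c(O)cc(OC(C)(C)C#C)cc1O | intermediate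
3 | 1-[2-(allyloxy)-6-hydroxy-4-(2-methylbut-3-yn-2-yloxy)phenyl]ethanone | CC(=O)c1c(O)cc(OC(C)(C)C#C)cc1OCC=C | intermediate
4 | 1-[7-(allyloxy)-5-hydroxy-2,2-dimethyl-2H-chromen-6-yl]ethanone | CC(=O)c1c(O)c2C=CC(C)(C)Oc2cc1OCC=C | intermediate
5 | 2,4,5-trihydroxybenzaldehyde | O=Cc1cc(O)c(O)cc1O | starting material
6 | 2-hydroxy-4,5-bis(triisopropylsilyloxy)benzaldehyde | O=Cc1cc(O[Si](C(C)C)(C(C)C)C(C)C)c(O[Si](C(C)C)(C(C)C)C(C)C)cc1O | intermediate
7 | 2-(methoxymethoxy)-4,5-bis(triisopropylsilyloxy)benzaldehyde | O=Cc1cc(O[Si](C(C)C)(C(C)C)C(C)C)c(O[Si](C(C)C)(C(C)C)C(C)C)cc1OCOC | intermediate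
8 | 2-(methoxymethoxy)-4,5-bis(triisopropylsilyloxy)benzoic acid | OC(=O)c1cc(O[Si](C(C)C)(C(C)C)C(C)C)c(O[Si](C(C)C)(C(C)C)C(C)C)cc1OCOC | intermediate
9 | 2-(methoxymethoxy)-4,5-bis(triisopropylsilyloxy)benzoyl chloride (not isolated) | ClC(=O)c1cc(O[Si](C(C)C)(C(C)C)C(C)C)c(O[Si](C(C)C)(C(C)C)C(C)C)cc1OCOC | intermediate
10 | 1-[7-(allyloxy)-5-hydroxy-2,2-dimethyl-2H-chromen-6-yl]-3-[2-(methoxymethoxy)-4,5-bis(triisopropylsilyloxy)phenyl]propane-1,3-dione | C=CCOc1cc2OC(C)(C)C=Cc2c(O)c1C(=O)CC(=O)c1cc(O[Si](C(C)C)(C(C)C)C(C)C)c(O[Si](C(C)C)(C(C)C)C(C)C)cc1OCOC | intermediate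
11 | 3-methylbuta-1,2-diene | CC(C)=C=C | starting material
12 | 2,3-dibromo-3-methylbut-1-ene (not isolated) | CC(C)(Br)C(Br)=C | intermediate
13 | 1,2-dibromo-3-methylbut-2-ene | CC(C)=C(Br)CBr | intermediate
14 | 1-[7-(allyloxy)-5-hydroxy-2,2-dimethyl-2H-chromen-6-yl]-2-(2-bromo-3-methylbut-2-enyl)-3-[2-(methoxymethoxy)-4,5-bis(triisopropylsilyloxy)phenyl]propane-1,3-dione, racemic at C2 | C=CCOc1cc2OC(C)(C)C=Cc2c(O)c1C(=O)C(CC(Br)=C(C)C)C(=O)c1cc(O[Si](C(C)C)(C(C)C)C(C)C)c(O[Si](C(C)C)(C(C)C)C(C)C)cc1OCOC | intermediate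
15 | 5-(allyloxy)-3-(2-bromo-3-methylbut-2-enyl)-2-[2-(methoxymethoxy)-4,5-bis(triisopropylsilyloxy)phenyl]-8,8-dimethyl-4H,8H-pyrano[2,3-h]chromen-4-one (not isolated) | C=CCOc1cc2OC(C)(C)C=Cc2c2oc(-c3cc(O[Si](C(C)C)(C(C)C)C(C)C)c(O[Si](C(C)C)(C(C)C)C(C)C)cc3OCOC)c(CC(Br)=C(C)C)c(=O)c12 | intermediate
16 | 5-(allyloxy)-3-(2-bromo-3-methylbut-2-enyl)-2-[2-hydroxy-4,5-bis(triisopropylsilyloxy)phenyl]-8,8-dimethyl-4H,8H-pyrano[2,3-h]chromen-4-one | C=CCOc1cc2OC(C)(C)C=Cc2c2oc(-c3cc(O[Si](C(C)C)(C(C)C)C(C)C)c(O[Si](C(C)C)(C(C)C)C(C)C)cc3O)c(CC(Br)=C(C)C)c(=O)c12 | intermediate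
17 | 5-O-allyl-6-deprenyl-4',5'-bis-O-(triisopropylsilyl)isocycloheterophyllin: the target skeleton with the oxepine closed, O-allyl in place of the 5-OH, H at C6 and OSi(iPr)3 on both ring B oxygens | C=CCOc1cc2OC(C)(C)C=Cc2c2oc3c(c(=O)c12)CC(=C(C)C)Oc1cc(O[Si](C(C)C)(C(C)C)C(C)C)c(O[Si](C(C)C)(C(C)C)C(C)C)cc1-3 | intermediate
18 | 6-allyl-6-deprenyl-4',5'-bis-O-(triisopropylsilyl)isocycloheterophyllin: as 17 but with free 5-OH and an allyl group on C6 | C=CCc1c2c(c3oc4c(c(=O)c3c1O)CC(=C(C)C)Oc1cc(O[Si](C(C)C)(C(C)C)C(C)C)c(O[Si](C(C)C)(C(C)C)C(C)C)cc1-4)C=CC(C)(C)O2 | intermediate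
19 | 4',5'-bis-O-(triisopropylsilyl)isocycloheterophyllin | CC(C)=CCc1c2c(c3oc4c(c(=O)c3c1O)CC(=C(C)C)Oc1cc(O[Si](C(C)C)(C(C)C)C(C)C)c(O[Si](C(C)C)(C(C)C)C(C)C)cc1-4)C=CC(C)(C)O2 | intermediate
20 | isocycloheterophyllin (achiral) | CC(C)=CCc1c2c(c3oc4c(c(=O)c3c1O)CC(=C(C)C)Oc1cc(O)c(O)cc1-4)C=CC(C)(C)O2 | target

**Total step count:** 14.
**Longest linear sequence:** 10 steps (steps 1, 2, 3, 7, 9, 10, 11, 12, 13, 14; the ring B branch through steps 4, 5, 6 is equally long).

**The three steps most likely to fail**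

Step 11, the proposed new ring closure. Oxidative addition of the hindered tetrasubstituted vinyl bromide to copper, or the seven-membered closure itself, may be too slow. The fallback uses known chemistry and sets out from 16. Miyaura borylation of the vinyl bromide (PdCl2(dppf), bis(pinacolato)diboron, KOAc, dioxane, 80 °C) gives the alkenyl pinacol boronate 5-(allyloxy)-2-[2-hydroxy-4,5-bis(triisopropylsilyloxy)phenyl]-8,8-dimethyl-3-[3-methyl-2-(4,4,5,5-tetramethyl-1,3,2-dioxaborolan-2-yl)but-2-enyl]-4H,8H-pyrano[2,3-h]chromen-4-one F1. An intramolecular Chan–Lam oxidative etherification (Cu(OAc)2, pyridine, 4 Å molecular sieves, air, CH2Cl2, 25 °C) then joins the 2'-hydroxyl to the boron-bearing alkene carbon and comes back to the route at 17.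

Step 3, the regiochemistry of the Claisen/pyran annulation. If the shift also goes to the carbon next to the allyl ether, the isomeric chromene contaminates 4. The fallback sets out from 2, whose two ortho positions are equivalent. Heating 2 (DMF, 130 °C) gives 1-(5,7-dihydroxy-2,2-dimethyl-2H-chromen-6-yl)ethanone F2 with no regiochemical choice. Mono-allylation (allyl bromide 1.0 equiv, K2CO3, acetone, 25 °C) is expected at the less hindered 7-hydroxyl, because the 5-hydroxyl sits between the acetyl group and the peri CH of the pyran ring; this selectivity is predicted, not established, and any 5-O-allyl isomer is removed by chromatography. The fallback comes back to the route at 4.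

Step 7, the direct C-aroylation of a di-ortho-substituted ketone enolate by a hindered aroyl chloride. The fallback sets out from 4, with the aroyl chloride 9 made as in step 7, and separates O-acylation from acyl migration. Pyridine and DMAP in CH2Cl2 give the aryl ester 6-acetyl-7-(allyloxy)-2,2-dimethyl-2H-chromen-5-yl 2-(methoxymethoxy)-4,5-bis(triisopropylsilyloxy)benzoate F3. A Baker–Venkataraman rearrangement (KOt-Bu, THF, 0 °C) then comes back to the route at 10.

**Further compounds**
F1 | step 11 | 5-(allyloxy)-2-[2-hydroxy-4,5-bis(triisopropylsilyloxy)phenyl]-8,8-dimethyl-3-[3-methyl-2-(4,4,5,5-tetramethyl-1,3,2-dioxaborolan-2-yl)but-2-enyl]-4H,8H-pyrano[2,3-h]chromen-4-one | C=CCOc1cc2OC(C)(C)C=Cc2c2oc(-c3cc(O[Si](C(C)C)(C(C)C)C(C)C)c(O[Si](C(C)C)(C(C)C)C(C)C)cc3O)c(CC(B3OC(C)(C)C(C)(C)O3)=C(C)C)c(=O)c12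
F2 | step 3 | 1-(5,7-dihydroxy-2,2-dimethyl-2H-chromen-6-yl)ethanone | CC(=O)c1c(O)cc2OC(C)(C)C=Cc2c1O
F3 | step 7 | 6-acetyl-7-(allyloxy)-2,2-dimethyl-2H-chromen-5-yl 2-(methoxymethoxy)-4,5-bis(triisopropylsilyloxy)benzoate | CC(=O)c1c(OCC=C)cc2OC(C)(C)C=Cc2c1OC(=O)c1cc(O[Si](C(C)C)(C(C)C)C(C)C)c(O[Si](C(C)C)(C(C)C)C(C)C)cc1OCOC
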